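**Retrosynthetic overview**

1. Target 23 ⇐ 3-O-angeloylation and desilylation of diol 18 ⇐ C3 reduction and C4 hydroxymethylation of the regiodefined C3–C4 silyl enol ether 16; C18 goes on last, anti to the C10 methyl.
2. 16 ⇐ bicyclo[3.1.0]hexan-2-one 15 by one isomerisation: the allylsilane forms C9–C10 (ring B) while the cyclopropane fusion bond C4–C10 breaks, so the cyclopentanone ring (C1, C2, C3, C4, C10) takes in the cyclopropane carbon C5 and becomes ring A.
3. Enabling feature of 15: ketone C3 is attached to cyclopropane carbon C4; C10 is the methyl-bearing, tertiary cyclopropane carbon; C5, the third cyclopropane carbon, carries exo the arm whose C9 reaches C10 through a six-membered transition state.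
4. 15 ⇐ acyclic α-diazo ketone 14 by catalytic asymmetric intramolecular cyclopropanation of the (E)-C5=C10 alkene; this is the only catalyst-controlled step, and C9, C4 and C3 are relayed from it.
5. 14 ⇐ two Johnson–Claisen rearrangements on geraniol-derived aldehyde 4 with (2-bromoallyl)trimethylsilane 5, isopropenylmagnesium bromide and diazoethane. Ring order: cyclopropane and cyclopentanone (step 10), then B and A together (step 11).

Key step: step 11

Assumption: labdane numbering is used, with the C4 hydroxymethyl carbon (trans to the C10 methyl) called C18 and the C4 methyl C19; the ligand antipode used in step 10 is the one that delivers 15.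

**Route**

Step 1
Reactants: 1 geraniol
Product: 2 tert-butyl{[(2E)-3,7-dimethylocta-2,6-dien-1-yl]oxy}diphenylsilane
Conditions: TBDPSCl, imidazole, CH2Cl2, 0 °C → rt
Reagents that add atoms: tert-butyl(chloro)diphenylsilane, CC(C)(C)[Si](Cl)(c1ccccc1)c1ccccc1
Why: Silyl ether formation on the primary allylic alcohol is routine and gives a group that should survive every step up to the final fluoride treatment.

Step 2
Reactants: 2 geranyl TBDPS ether
Product: 4 (4E)-6-[(tert-butyldiphenylsilyl)oxy]-4-methylhex-4-enal, via epoxide 3 (not isolated)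
Conditions: mCPBA, NaHCO3, CH2Cl2, −20 → 0 °C; then H5IO6, THF/H2O, 0 °C
Reagents that add atoms: 3-chloroperoxybenzoic acid, OOC(=O)c1cccc(Cl)c1
Why: Prilezhaev epoxidation should prefer the electron-richer 6,7-alkene remote from the allylic oxygen, and periodic acid hydrolyses the epoxide and cleaves the glycol (Malaprade cleavage) without touching the (E)-2,3-alkene.

Step 3
Reactants: 4 (4E)-6-[(tert-butyldiphenylsilyl)oxy]-4-methylhex-4-enal; 5 (2-bromoallyl)trimethylsilane
Product: 7 (6E)-8-[(tert-butyldiphenylsilyl)oxy]-6-methyl-2-[(trimethylsilyl)methyl]octa-1,6-dien-3-ol (racemic), via Grignard reagent 6 (not isolated)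
Conditions: 5, Mg, THF, 40 °C; then 4, −78 → 0 °C; H2O work-up
Reagents that add atoms: magnesium, [Mg] (in 6 only)
Why: Grignard 1,2-addition of the 2-(silylmethyl)vinyl reagent to the aldehyde gives the allylic alcohol, whose racemic carbinol centre is erased in step 4.

Step 4
Reactants: 7 allylic alcohol
Product: 8 ethyl (4Z,8E)-10-[(tert-butyldiphenylsilyl)oxy]-8-methyl-4-[(trimethylsilyl)methyl]deca-4,8-dienoate
Conditions: MeC(OEt)3, EtCO2H (cat.), 140 °C, removal of EtOH
Reagents that add atoms: triethyl orthoacetate, CCOC(C)(OCC)OCC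
Why: The Johnson–Claisen rearrangement through a chair transition state with the carbinol substituent pseudo-equatorial should place the new two-carbon arm trans to C11 on the C8=C9 alkene, which is the (Z)-allylsilane geometry needed in step 11.

Step 5
Reactants: 8 ester
Product: 9 (4Z,8E)-10-[(tert-butyldiphenylsilyl)oxy]-8-methyl-4-[(trimethylsilyl)methyl]deca-4,8-dienal
Conditions: DIBAL-H (1.05 equiv), CH2Cl2, −78 °C; Rochelle salt work-up
Reagents that add atoms: none
Why: DIBAL-H half-reduction stops at the tetrahedral aluminium hemiacetal at −78 °C, which gives the aldehyde on work-up.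

Step 6
Reactants: 9 aldehyde
Product: 10 (6Z,10E)-12-[(tert-butyldiphenylsilyl)oxy]-2,10-dimethyl-6-[(trimethylsilyl)methyl]dodeca-1,6,10-trien-3-ol (racemic)
Conditions: isopropenylmagnesium bromide, THF, −78 → 0 °C; H2O work-up
Reagents that add atoms: isopropenylmagnesium bromide, C=C(C)[Mg]Br
Why: Grignard 1,2-addition sets up the second orthoester Claisen rearrangement; the new carbinol centre is again erased in the next step.

Step 7
Reactants: 10 allylic alcohol
Product: 11 ethyl (4E,8Z,12E)-14-[(tert-butyldiphenylsilyl)oxy]-4,12-dimethyl-8-[(trimethylsilyl)methyl]tetradeca-4,8,12-trienoate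
Conditions: MeC(OEt)3, EtCO2H (cat.), 140 °C, removal of EtOH
Reagents that add atoms: triethyl orthoacetate, CCOC(C)(OCC)OCC
Why: The second Johnson–Claisen rearrangement should give the (E)-C5=C10 trisubstituted alkene by the same chair preference and completes the carbon chain up to C3.

Step 8
Reactants: 11 ester
Product: 12 (4E,8Z,12E)-14-[(tert-butyldiphenylsilyl)oxy]-4,12-dimethyl-8-[(trimethylsilyl)methyl]tetradeca-4,8,12-trienoic acid
Conditions: LiOH·H2O, THF/MeOH/H2O, rt; then dilute HCl to pH 4, 0 °C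
Reagents that add atoms: lithium hydroxide, [Li+].[OH-]
Why: Saponification is unproblematic here, and the cold, weakly acidic work-up is chosen to spare the allylsilane.

Step 9
Reactants: 12 acid
Product: 14 (6E,10Z,14E)-16-[(tert-butyldiphenylsilyl)oxy]-2-diazo-6,14-dimethyl-10-[(trimethylsilyl)methyl]hexadeca-6,10,14-trien-3-one, via mixed anhydride 13 (not isolated)
Conditions: i-BuOCOCl, N-methylmorpholine, THF, −15 °C; then CH3CHN2 (Et2O solution), −15 → 0 °C
Reagents that add atoms: diazoethane, CC=[N+]=[N-]; isobutyl chloroformate, CC(C)COC(Cl)=O (in 13 only)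
Why: Acylation of a diazoalkane by a mixed carbonic anhydride (Arndt–Eistert-type diazo ketone synthesis) gives the α-methyl α-diazo ketone without the HCl that an acid chloride route would release next to the allylsilane.

Step 10
Reactants: 14 α-diazo ketone
Product: 15 (1R,5S,6S)-6-{(3Z,7E)-9-[(tert-butyldiphenylsilyl)oxy]-7-methyl-3-[(trimethylsilyl)methyl]nona-3,7-dien-1-yl}-1,5-dimethylbicyclo[3.1.0]hexan-2-one
Conditions: CuOTf·½C6H6 (5 mol %), tBu-box (6 mol %, the enantiomer that gives the drawn configuration), CH2Cl2, rt, slow addition of 14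
Reagents that add atoms: none
Why: In this Cu(I)/bis(oxazoline)-catalysed asymmetric intramolecular cyclopropanation the carbenoid adds to the (E)-C5=C10 alkene, the only one that closes a five-membered ring, so the ligand fixes C4, C5 and C10 at once and the stereospecific syn addition places the arm on C5 exo.

Step 11
Reactants: 15 bicyclo[3.1.0]hexan-2-one
Product: 16 (5S,9R,10S)-15-[(tert-butyldiphenylsilyl)oxy]-3-[(trimethylsilyl)oxy]-18-norlabda-3,8(17),13E-triene (trans-decalin; 10α-methyl; 5β-H; 9β-H)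
Conditions: Me3SiNTf2 (10 mol %), 2,6-di-tert-butyl-4-methylpyridine (15 mol %), CH2Cl2, −78 → −30 °C
Reagents that add atoms: none
Why: The silyl Lewis acid silylates the C3 carbonyl oxygen, the cyclopropane fusion bond C4–C10 breaks as C9 of the allylsilane attacks C10 from the side opposite C4, and loss of Me3Si+ from the β-silyl cation at C8 gives the 8(17)-methylidene and returns the catalyst, so the step is a net isomerisation to the C3–C4 silyl enol ether. The reaction type is the Lewis-acid-promoted opening of an acylcyclopropane with participation of a tethered olefin (a cation–olefin cyclisation initiated by a cyclopropyl ketone, known for 5-methyl-6-alkenylbicyclo[3.1.0]hexan-2-ones to cleave the ring-fusion bond with inversion at the methyl-bearing carbon), terminated here by an allylsilane as in a Hosomi–Sakurai reaction with silyl transfer to the enolate oxygen. Ring B closes 6-endo-trig with respect to C8=C9 and 6-exo-tet with respect to the breaking C4–C10 bond, while ring A is not closed but arises from the cyclopentanone ring by one-carbon expansion, C5 becoming a ring member. C10 is set by inversion, so the exo arm on C5 (inherited from the (E)-alkene of 14) translates into the trans ring fusion; C9 is set by the chair transition state with the (Z)-allylsilane, which puts C11 equatorial; C5 is carried over unchanged. The step needs cleavage of C4–C10 and not of the outer bond C4–C5, although the latter overlaps better with the carbonyl π system; this is secured by the tether, which reaches only C10 in a six-membered transition state, and by the tertiary character of C10, and the hindered base suppresses protodesilylation.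

Step 12
Reactants: 16 silyl enol ether
Product: 17 (4S,5S,9R,10S)-15-[(tert-butyldiphenylsilyl)oxy]-18-hydroxylabda-8(17),13E-dien-3-one
Conditions: 37 % aq. HCHO, Sc(OTf)3 (10 mol %), THF, 0 °C → rt
Reagents that add atoms: formaldehyde, C=O
Why: In this aqueous Lewis-acid-catalysed Mukaiyama aldol (hydroxymethylation) of the regiodefined tetrasubstituted silyl enol ether, formaldehyde should attack C4 on the face opposite the axial C10 methyl, which makes CH2OH equatorial and the C4 methyl axial.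

Step 13
Reactants: 17 hydroxy ketone
Product: 18 (3R,4S,5S,9R,10S)-15-[(tert-butyldiphenylsilyl)oxy]labda-8(17),13E-diene-3,18-diol
Conditions: NaBH4, MeOH, 0 °C
Reagents that add atoms: none
Why: Borohydride reduction by axial attack on the C3 face that carries no axial methyl group (both axial methyls lie on the other face) should give the equatorial 3-alcohol.

Step 14
Reactants: 18 diol
Product: 19 (3R,4S,5S,9R,10S)-18-[(tert-butyldimethylsilyl)oxy]-15-[(tert-butyldiphenylsilyl)oxy]labda-8(17),13E-dien-3-ol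
Conditions: TBSCl (1.1 equiv), imidazole, DMF, 0 °C
Reagents that add atoms: tert-butyl(chloro)dimethylsilane, CC(C)(C)[Si](C)(C)Cl
Why: Silylation should discriminate the primary C18 hydroxyl from the secondary C3 hydroxyl next to the quaternary C4.

Step 15
Reactants: 19 3-alcohol; 20 angelic acid
Product: 22 (3R,4S,5S,9R,10S)-18-[(tert-butyldimethylsilyl)oxy]-15-[(tert-butyldiphenylsilyl)oxy]labda-8(17),13E-dien-3-yl (2Z)-2-methylbut-2-enoate, via mixed anhydride 21 (not isolated)
Conditions: 20, 2,4,6-Cl3C6H2COCl, Et3N, toluene, rt; then 19, toluene, 80 °C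
Reagents that add atoms: 2,4,6-trichlorobenzoyl chloride, O=C(Cl)c1c(Cl)cc(Cl)cc1Cl (in 21 only)
Why: Yamaguchi-type esterification through the preformed mixed anhydride, run without DMAP to limit Z→E isomerisation to the tiglate, acylates the only free hydroxyl.

Step 16
Reactants: 22 bis-silyl ether
Product: 23 (3R,4S,5S,9R,10S)-15,18-dihydroxylabda-8(17),13E-dien-3-yl (2Z)-2-methylbut-2-enoate
Conditions: HF·pyridine, pyridine, THF, 0 °C → rt
Reagents that add atoms: none
Why: Buffered fluoride desilylation removes both silyl ethers under mildly acidic conditions that should not promote 3→18 acyl migration or angelate isomerisation.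

**Compound list**

1 | geraniol | CC(C)=CCC/C(C)=C/CO | starting material
2 | geranyl tert-butyldiphenylsilyl ether | CC(C)=CCC/C(C)=C/CO[Si](c1ccccc1)(c1ccccc1)C(C)(C)C | intermediate
3 | 6,7-epoxygeranyl tert-butyldiphenylsilyl ether (racemic, not isolated) | CC1(C)OC1CC/C(C)=C/CO[Si](c1ccccc1)(c1ccccc1)C(C)(C)C | intermediate
4 | (4E)-6-[(tert-butyldiphenylsilyl)oxy]-4-methylhex-4-enal | O=CCC/C(C)=C/CO[Si](c1ccccc1)(c1ccccc1)C(C)(C)C | intermediate
5 | (2-bromoallyl)trimethylsilane | C=C(Br)C[Si](C)(C)C | starting material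
6 | [3-(trimethylsilyl)prop-1-en-2-yl]magnesium bromide (not isolated) | C=C([Mg]Br)C[Si](C)(C)C | intermediate
7 | (6E)-8-[(tert-butyldiphenylsilyl)oxy]-6-methyl-2-[(trimethylsilyl)methyl]octa-1,6-dien-3-ol (racemic) | C=C(C[Si](C)(C)C)C(O)CC/C(C)=C/CO[Si](c1ccccc1)(c1ccccc1)C(C)(C)C | intermediate
8 | ethyl (4Z,8E)-10-[(tert-butyldiphenylsilyl)oxy]-8-methyl-4-[(trimethylsilyl)methyl]deca-4,8-dienoate | CCOC(=O)CC/C(C[Si](C)(C)C)=C/CC/C(C)=C/CO[Si](c1ccccc1)(c1ccccc1)C(C)(C)C | intermediate
9 | (4Z,8E)-10-[(tert-butyldiphenylsilyl)oxy]-8-methyl-4-[(trimethylsilyl)methyl]deca-4,8-dienal | O=CCC/C(C[Si](C)(C)C)=C/CC/C(C)=C/CO[Si](c1ccccc1)(c1ccccc1)C(C)(C)C | intermediate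
10 | (6Z,10E)-12-[(tert-butyldiphenylsilyl)oxy]-2,10-dimethyl-6-[(trimethylsilyl)methyl]dodeca-1,6,10-trien-3-ol (racemic) | C=C(C)C(O)CC/C(C[Si](C)(C)C)=C/CC/C(C)=C/CO[Si](c1ccccc1)(c1ccccc1)C(C)(C)C | intermediate
11 | ethyl (4E,8Z,12E)-14-[(tert-butyldiphenylsilyl)oxy]-4,12-dimethyl-8-[(trimethylsilyl)methyl]tetradeca-4,8,12-trienoate | CCOC(=O)CC/C(C)=C/CC/C(C[Si](C)(C)C)=C/CC/C(C)=C/CO[Si](c1ccccc1)(c1ccccc1)C(C)(C)C | intermediate
12 | (4E,8Z,12E)-14-[(tert-butyldiphenylsilyl)oxy]-4,12-dimethyl-8-[(trimethylsilyl)methyl]tetradeca-4,8,12-trienoic acid | OC(=O)CC/C(C)=C/CC/C(C[Si](C)(C)C)=C/CC/C(C)=C/CO[Si](c1ccccc1)(c1ccccc1)C(C)(C)C | intermediate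
13 | isobutyl carbonic mixed anhydride of 12 (not isolated) | CC(C)COC(=O)OC(=O)CC/C(C)=C/CC/C(C[Si](C)(C)C)=C/CC/C(C)=C/CO[Si](c1ccccc1)(c1ccccc1)C(C)(C)C | intermediate
14 | (6E,10Z,14E)-16-[(tert-butyldiphenylsilyl)oxy]-2-diazo-6,14-dimethyl-10-[(trimethylsilyl)methyl]hexadeca-6,10,14-trien-3-one | CC(=[N+]=[N-])C(=O)CC/C(C)=C/CC/C(C[Si](C)(C)C)=C/CC/C(C)=C/CO[Si](c1ccccc1)(c1ccccc1)C(C)(C)C | intermediate
15 | (1R,5S,6S)-6-{(3Z,7E)-9-[(tert-butyldiphenylsilyl)oxy]-7-methyl-3-[(trimethylsilyl)methyl]nona-3,7-dien-1-yl}-1,5-dimethylbicyclo[3.1.0]hexan-2-one (arm on C6 exo, trans to the five-membered ring) | C[C@]12C(=O)CC[C@@]1(C)[C@@H]2CC/C(C[Si](C)(C)C)=C/CC/C(C)=C/CO[Si](c1ccccc1)(c1ccccc1)C(C)(C)C | intermediate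
16 | (5S,9R,10S)-15-[(tert-butyldiphenylsilyl)oxy]-3-[(trimethylsilyl)oxy]-18-norlabda-3,8(17),13E-triene | C=C1CC[C@H]2[C@@](C)(CCC(O[Si](C)(C)C)=C2C)[C@@H]1CC/C(C)=C/CO[Si](c1ccccc1)(c1ccccc1)C(C)(C)C | intermediate
17 | (4S,5S,9R,10S)-15-[(tert-butyldiphenylsilyl)oxy]-18-hydroxylabda-8(17),13E-dien-3-one | C=C1CC[C@H]2[C@@](C)(CCC(=O)[C@]2(C)CO)[C@@H]1CC/C(C)=C/CO[Si](c1ccccc1)(c1ccccc1)C(C)(C)C | intermediate
18 | (3R,4S,5S,9R,10S)-15-[(tert-butyldiphenylsilyl)oxy]labda-8(17),13E-diene-3,18-diol | C=C1CC[C@H]2[C@@](C)(CC[C@@H](O)[C@]2(C)CO)[C@@H]1CC/C(C)=C/CO[Si](c1ccccc1)(c1ccccc1)C(C)(C)C | intermediate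
19 | (3R,4S,5S,9R,10S)-18-[(tert-butyldimethylsilyl)oxy]-15-[(tert-butyldiphenylsilyl)oxy]labda-8(17),13E-dien-3-ol | C=C1CC[C@H]2[C@@](C)(CC[C@@H](O)[C@]2(C)CO[Si](C)(C)C(C)(C)C)[C@@H]1CC/C(C)=C/CO[Si](c1ccccc1)(c1ccccc1)C(C)(C)C | intermediate
20 | angelic acid, (2Z)-2-methylbut-2-enoic acid | C/C=C(/C)C(=O)O | starting material
21 | angelic 2,4,6-trichlorobenzoic mixed anhydride (not isolated) | C/C=C(/C)C(=O)OC(=O)c1c(Cl)cc(Cl)cc1Cl | intermediate
22 | (3R,4S,5S,9R,10S)-18-[(tert-butyldimethylsilyl)oxy]-15-[(tert-butyldiphenylsilyl)oxy]labda-8(17),13E-dien-3-yl (2Z)-2-methylbut-2-enoate | C=C1CC[C@H]2[C@@](C)(CC[C@@H](OC(=O)/C(C)=C\C)[C@]2(C)CO[Si](C)(C)C(C)(C)C)[C@@H]1CC/C(C)=C/CO[Si](c1ccccc1)(c1ccccc1)C(C)(C)C | intermediate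
23 | (3R,4S,5S,9R,10S)-15,18-dihydroxylabda-8(17),13E-dien-3-yl (2Z)-2-methylbut-2-enoate (ent-labdane: 10α-methyl, 5β-H, 9β-H, 3α-O equatorial, 4α-methyl, 4β-CH2OH) | C=C1CC[C@H]2[C@@](C)(CC[C@@H](OC(=O)/C(C)=C\C)[C@]2(C)CO)[C@@H]1CC/C(C)=C/CO | target

**Step count and risks**

Total steps: 16. Longest linear sequence: 16 (geraniol 1 → 23); 5 and 20 enter as purchased partners.

Steps most likely to fail:

1. Step 11. The outer cyclopropane bond C4–C5 may ionise instead (with hydride shift), the C10 cation may lose a proton before ring B closes, or the allylsilane may be protodesilylated. The fallback sets out from 11 and returns at 16; it turns the cyclopropane into a donor–acceptor cyclopropane with a removable sulfone, which stabilises charge at C4 without a stereoelectronic demand. Ester 11 is condensed with lithiated methyl phenyl sulfone (2.2 equiv, THF, −78 → 0 °C) to the β-keto sulfone F1. Diazo transfer (p-ABSA, Et3N, MeCN) gives the α-diazo-β-keto sulfone F2. Cu(I)/bis(oxazoline)-catalysed intramolecular cyclopropanation, a well-used reaction for this substrate class, gives the 1-(phenylsulfonyl)bicyclo[3.1.0]hexan-2-one F3. Lewis acid (TMSOTf cat., CH2Cl2, −78 °C) then opens C4–C10 with the same allylsilane capture and gives, after aqueous work-up, the decalin β-keto sulfone F4. C-Methylation (K2CO3, MeI, DMF) gives the 4-methyl-4-sulfonyl ketone F5. Reductive desulfonylation with SmI2 (THF, −78 °C) forms the C3–C4 enolate regiospecifically, and silylation (TMSCl, Et3N) gives 16.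

2. Step 10. The methyl-substituted copper carbenoid may show insufficient enantioface discrimination. The fallback sets out from 14 and returns at 15; it replaces catalyst control by a covalent resolution. Achiral Cu(acac)2 (CH2Cl2, reflux, slow addition) gives racemic 15, that is 15 together with its enantiomer F6. Lithiated (S)-N,S-dimethyl-S-phenylsulfoximine (THF, −78 °C) adds to the ketone and gives the diastereomeric β-hydroxy sulfoximines F7 (from 15) and F8 (from F6), which are separated by chromatography. Thermolysis of F7 (toluene, 110 °C) releases 15.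

3. Step 15. The angelate may isomerise to the tiglate during a slow acylation of the hindered C3 hydroxyl. The fallback sets out from 19 and returns at 22; it builds the (Z)-alkene on the molecule instead of transferring it. Alcohol 19 is esterified with 2-[bis(2,2,2-trifluoroethoxy)phosphoryl]propanoic acid (DCC, DMAP, CH2Cl2) to the phosphonate ester F9. Still–Gennari olefination (KHMDS, 18-crown-6, THF, −78 °C, acetaldehyde) then gives 22.

Further compounds
F1 | step 11 | (5E,9Z,13E)-15-[(tert-butyldiphenylsilyl)oxy]-5,13-dimethyl-1-(phenylsulfonyl)-9-[(trimethylsilyl)methyl]pentadeca-5,9,13-trien-2-one | O=S(=O)(CC(=O)CC/C(C)=C/CC/C(C[Si](C)(C)C)=C/CC/C(C)=C/CO[Si](c1ccccc1)(c1ccccc1)C(C)(C)C)c1ccccc1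
F2 | step 11 | (5E,9Z,13E)-15-[(tert-butyldiphenylsilyl)oxy]-1-diazo-5,13-dimethyl-1-(phenylsulfonyl)-9-[(trimethylsilyl)methyl]pentadeca-5,9,13-trien-2-one | O=S(=O)(C(=[N+]=[N-])C(=O)CC/C(C)=C/CC/C(C[Si](C)(C)C)=C/CC/C(C)=C/CO[Si](c1ccccc1)(c1ccccc1)C(C)(C)C)c1ccccc1
F3 | step 11 | (1S,5S,6S)-6-{(3Z,7E)-9-[(tert-butyldiphenylsilyl)oxy]-7-methyl-3-[(trimethylsilyl)methyl]nona-3,7-dien-1-yl}-5-methyl-1-(phenylsulfonyl)bicyclo[3.1.0]hexan-2-one | O=S(=O)(c1ccccc1)[C@]12C(=O)CC[C@@]1(C)[C@@H]2CC/C(C[Si](C)(C)C)=C/CC/C(C)=C/CO[Si](c1ccccc1)(c1ccccc1)C(C)(C)C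
F4 | step 11 | 15-[(tert-butyldiphenylsilyl)oxy]-4-(phenylsulfonyl)-18,19-dinorlabda-8(17),13E-dien-3-one (ring stereocentres C5, C9, C10 as in 16; C4 epimers) | C=C1CC[C@H]2[C@@](C)(CCC(=O)C2S(=O)(=O)c2ccccc2)[C@@H]1CC/C(C)=C/CO[Si](c1ccccc1)(c1ccccc1)C(C)(C)C
F5 | step 11 | 15-[(tert-butyldiphenylsilyl)oxy]-4-(phenylsulfonyl)-18-norlabda-8(17),13E-dien-3-one (ring stereocentres C5, C9, C10 as in 16; C4 not controlled) | C=C1CC[C@H]2[C@@](C)(CCC(=O)C2(C)S(=O)(=O)c2ccccc2)[C@@H]1CC/C(C)=C/CO[Si](c1ccccc1)(c1ccccc1)C(C)(C)C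
F6 | step 10 | (1S,5R,6R)-enantiomer of 15 | C[C@@]12C(=O)CC[C@]1(C)[C@H]2CC/C(C[Si](C)(C)C)=C/CC/C(C)=C/CO[Si](c1ccccc1)(c1ccccc1)C(C)(C)C
F7 | step 10 | β-hydroxy sulfoximine from 15 and (S)-N,S-dimethyl-S-phenylsulfoximine (carbinol configuration not assigned) | C[C@]12C(O)(C[S@@](=O)(=NC)c3ccccc3)CC[C@@]1(C)[C@@H]2CC/C(C[Si](C)(C)C)=C/CC/C(C)=C/CO[Si](c1ccccc1)(c1ccccc1)C(C)(C)C
F8 | step 10 | β-hydroxy sulfoximine from F6 and (S)-N,S-dimethyl-S-phenylsulfoximine (carbinol configuration not assigned) | C[C@@]12C(O)(C[S@@](=O)(=NC)c3ccccc3)CC[C@]1(C)[C@H]2CC/C(C[Si](C)(C)C)=C/CC/C(C)=C/CO[Si](c1ccccc1)(c1ccccc1)C(C)(C)C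
F9 | step 15 | 3-O-{2-[bis(2,2,2-trifluoroethoxy)phosphoryl]propanoyl} derivative of 19 | C=C1CC[C@H]2[C@@](C)(CC[C@@H](OC(=O)C(C)P(=O)(OCC(F)(F)F)OCC(F)(F)F)[C@]2(C)CO[Si](C)(C)C(C)(C)C)[C@@H]1CC/C(C)=C/CO[Si](c1ccccc1)(c1ccccc1)C(C)(C)C
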